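## Retrosynthetic overview

1. Lespeflorin C6 comes from one acidic unmasking of its 2',4'-bis-MOM, α-O-SiEt3, 4-O-acetyl derivative.
2. The key cut is the C(=O)–CH(O) bond, and both of its carbons start as aldehyde carbons. The aromatic aldehyde carbon is inverted into an aroyl anion equivalent, a lithiated α-silyloxy phosphonate on a TADDOL phosphorus. This adds to 4-acetoxyphenylacetaldehyde, passes its silyl group to the new alkoxide and expels the phosphorus unit, so the S centre is set in the bond-forming event.
3. The aroyl part comes from a double Stille prenylation of MOM-protected 3,5-dibromo-2,4-dihydroxybenzaldehyde.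
4. The acceptor aldehyde comes from an aldehyde-selective Wacker oxidation of 4-acetoxystyrene. The chiral silyl phosphite comes from (R,R)-TADDOL, PCl3 and Et3SiOH.
5. No ring is formed; both benzene rings are bought intact.

Assumption 1: the (R,R)-TADDOL phosphorus unit is taken to direct attack to the Re face of aldehyde 5, which gives S. If the first run gives the R product, the equally available (S,S)-TADDOL is used with no other change.

Assumption 2: 3,5-dibromo-2,4-dihydroxybenzaldehyde is taken as a catalogue compound.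

## Route

Step 1
Reactants: 1 3,5-dibromo-2,4-dihydroxybenzaldehyde
Product: 2 3,5-dibromo-2,4-bis(methoxymethoxy)benzaldehyde
Conditions: NaH (2.4 equiv), MOMCl (2.4 equiv), DMF, 0 °C → rt
Reagents that add atoms: chloromethyl methyl ether, COCCl
Why: Williamson-type O-alkylation of the two acidic phenoxides masks both phenols as base-stable acetals that survive the later stannane, amide base and carbanion chemistry.

Step 2
Reactants: 2 3,5-dibromo-2,4-bis(methoxymethoxy)benzaldehyde
Product: 3 2,4-bis(methoxymethoxy)-3,5-bis(3-methylbut-2-en-1-yl)benzaldehyde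
Conditions: prenylSnBu3 (2.6 equiv), Pd(PPh3)4 (8 mol %), DMF, 100 °C, 16 h
Reagents that add atoms: tributyl(3-methylbut-2-en-1-yl)stannane, CCCC[Sn](CCCC)(CCCC)CC=C(C)C
Why: In this double Stille coupling zerovalent palladium inserts into both C–Br bonds and the crowded aryl-allyl palladium intermediate eliminates at the less hindered allyl terminus to give linear prenyl groups, while the neutral stannane leaves the aldehyde and MOM groups alone.

Step 3
Reactants: 4 4-ethenylphenyl acetate (4-acetoxystyrene)
Product: 5 4-(2-oxoethyl)phenyl acetate (4-acetoxyphenylacetaldehyde)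
Conditions: PdCl2(MeCN)2 (5 mol %), 1,4-benzoquinone (1.15 equiv), H2O (1.1 equiv), t-BuOH, 85 °C, 1 h
Reagents that add atoms: water, O
Why: In this aldehyde-selective (anti-Markovnikov) Wacker oxidation of a styrene the bulky t-BuOH attacks the terminal carbon of the alkene complex of divalent palladium and the enol ether formed is hydrolysed to the arylacetaldehyde, with the aryl acetate untouched in the neutral medium.

Step 4
Reactants: 6 (R,R)-TADDOL, (4R,5R)-2,2-dimethyl-α,α,α',α'-tetraphenyl-1,3-dioxolane-4,5-dimethanol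
Product: 8 (3aR,8aR)-2,2-dimethyl-4,4,8,8-tetraphenyl-6-(triethylsilyloxy)tetrahydro-[1,3]dioxolo[4,5-e][1,3,2]dioxaphosphepine (TADDOL triethylsilyl phosphite), via chlorophosphite 7 (not isolated)
Conditions: PCl3 (1.0 equiv), Et3N (3.3 equiv), THF, 0 °C; then Et3SiOH (1.0 equiv), 0 °C → rt; filter under Ar, concentrate, use crude
Reagents that add atoms: phosphorus trichloride, ClP(Cl)Cl; triethylsilanol, CC[Si](O)(CC)CC
Why: Stepwise substitution at trivalent phosphorus closes the seven-membered cyclic chlorophosphite on the diol and then replaces the last chloride by silanolate, without touching the two carbon stereocentres of the diol.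

Step 5
Reactants: 3 2,4-bis(methoxymethoxy)-3,5-bis(3-methylbut-2-en-1-yl)benzaldehyde; 8 TADDOL triethylsilyl phosphite; 5 4-(2-oxoethyl)phenyl acetate
Product: 12 (S)-4-{3-[2,4-bis(methoxymethoxy)-3,5-bis(3-methylbut-2-en-1-yl)phenyl]-3-oxo-2-(triethylsilyloxy)propyl}phenyl acetate, via silyloxyphosphonate 9 (not isolated), via lithiated silyloxyphosphonate 10 (not isolated), via lithium aldolate 11 (not isolated)
Conditions: 3 + 8 (1.1 equiv), THF, 60 °C; cool to −78 °C, LiN(i-Pr)2 (LDA, 1.05 equiv), 30 min; 5 (1.5 equiv, precooled in THF), −78 → 0 °C; AcOH quench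
Reagents that add atoms: none
Why: Proposed new method: Abramov addition of 8 to 3 gives 9, whose deprotonation gives the aryl- and phosphonate-stabilised α-silyloxy carbanion 10, an aroyl anion equivalent that is the same intermediate as in the metallophosphite-catalysed enantioselective cross silyl benzoin reaction (reached there from an acylsilane by Brook rearrangement) and in the racemic benzoin synthesis with lithiated α-silyloxybenzylphosphonates, so it should attack the aldehyde carbon of 5 on the Re face from within the C2-symmetric tetraphenyl pocket to set the S carbinol centre, after which a 1,4 O-to-O silyl shift in 11 and loss of lithium phosphite reveal the ketone with fixed regiochemistry and without breaking any bond at the new centre.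

Step 6
Reactants: 12 (S)-4-{3-[2,4-bis(methoxymethoxy)-3,5-bis(3-methylbut-2-en-1-yl)phenyl]-3-oxo-2-(triethylsilyloxy)propyl}phenyl acetate
Product: 13 Lespeflorin C6, (S)-1-[2,4-dihydroxy-3,5-bis(3-methylbut-2-en-1-yl)phenyl]-2-hydroxy-3-(4-hydroxyphenyl)propan-1-one
Conditions: conc. aq HCl (to 0.3 M), MeOH–THF 4:1, 40 °C, 6 h
Reagents that add atoms: none
Why: Acid-catalysed acetal exchange (both MOM groups), silyl ether solvolysis and transesterification of the aryl acetate run together in methanol, no bond at the stereocentre is broken, and dilute acid at 40 °C is the routine window in which ortho-prenyl phenols do not close to chromans and the ketol does not enolise.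

## Compound list

1 | 3,5-dibromo-2,4-dihydroxybenzaldehyde | O=Cc1cc(Br)c(O)c(Br)c1O | starting material
2 | 3,5-dibromo-2,4-bis(methoxymethoxy)benzaldehyde | O=Cc1cc(Br)c(OCOC)c(Br)c1OCOC | intermediate
3 | 2,4-bis(methoxymethoxy)-3,5-bis(3-methylbut-2-en-1-yl)benzaldehyde | O=Cc1cc(CC=C(C)C)c(OCOC)c(CC=C(C)C)c1OCOC | intermediate
4 | 4-ethenylphenyl acetate | CC(=O)Oc1ccc(C=C)cc1 | starting material
5 | 4-(2-oxoethyl)phenyl acetate | CC(=O)Oc1ccc(CC=O)cc1 | intermediate
6 | (R,R)-TADDOL | CC1(C)O[C@H]([C@@H](O1)C(O)(c2ccccc2)c3ccccc3)C(O)(c4ccccc4)c5ccccc5 | starting material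
7 | (3aR,8aR)-6-chloro-2,2-dimethyl-4,4,8,8-tetraphenyltetrahydro-[1,3]dioxolo[4,5-e][1,3,2]dioxaphosphepine, formed in the flask | CC1(C)O[C@@H]2[C@@H](O1)C(c3ccccc3)(c4ccccc4)OP(Cl)OC2(c5ccccc5)c6ccccc6 | intermediate
8 | TADDOL triethylsilyl phosphite (6-triethylsilyloxy analogue of 7) | CC1(C)O[C@@H]2[C@@H](O1)C(c3ccccc3)(c4ccccc4)OP(O[Si](CC)(CC)CC)OC2(c5ccccc5)c6ccccc6 | intermediate
9 | TADDOL {[2,4-bis(methoxymethoxy)-3,5-diprenylphenyl](triethylsilyloxy)methyl}phosphonate, both epimers at the P-bearing carbon, formed in the flask | CC1(C)O[C@@H]2[C@@H](O1)C(c3ccccc3)(c4ccccc4)OP(=O)(C(O[Si](CC)(CC)CC)c7cc(CC=C(C)C)c(OCOC)c(CC=C(C)C)c7OCOC)OC2(c5ccccc5)c6ccccc6 | intermediate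
10 | α-lithio derivative of 9 (aroyl anion equivalent), formed in the flask | CC1(C)O[C@@H]2[C@@H](O1)C(c3ccccc3)(c4ccccc4)OP(=O)([C-](O[Si](CC)(CC)CC)c7cc(CC=C(C)C)c(OCOC)c(CC=C(C)C)c7OCOC)OC2(c5ccccc5)c6ccccc6.[Li+] | intermediate
11 | lithium aldolate from 10 and 5, S at the new carbinol carbon, quaternary carbon undefined, formed in the flask | CC1(C)O[C@@H]2[C@@H](O1)C(c3ccccc3)(c4ccccc4)OP(=O)(C(O[Si](CC)(CC)CC)(c7cc(CC=C(C)C)c(OCOC)c(CC=C(C)C)c7OCOC)[C@@H]([O-])Cc8ccc(OC(C)=O)cc8)OC2(c5ccccc5)c6ccccc6.[Li+] | intermediate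
12 | (S)-4-{3-[2,4-bis(methoxymethoxy)-3,5-bis(3-methylbut-2-en-1-yl)phenyl]-3-oxo-2-(triethylsilyloxy)propyl}phenyl acetate | CC(C)=CCc1cc(C(=O)[C@@H](O[Si](CC)(CC)CC)Cc2ccc(OC(C)=O)cc2)c(OCOC)c(CC=C(C)C)c1OCOC | intermediate
13 | Lespeflorin C6, (S)-1-[2,4-dihydroxy-3,5-bis(3-methylbut-2-en-1-yl)phenyl]-2-hydroxy-3-(4-hydroxyphenyl)propan-1-one | CC(C)=CCc1cc(C(=O)[C@@H](O)Cc2ccc(O)cc2)c(O)c(CC=C(C)C)c1O | target

## Step count and risks

Total step count: 6.
Longest linear sequence: 4 (steps 1, 2, 5, 6).

**Most likely to fail, first: step 5.**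
- Carbanion 10 may enolise the arylacetaldehyde 5 instead of adding to it.
- The Abramov addition of the bulky phosphite may be slow.
- The level and sense of induction with an aliphatic acceptor are untested. An ee below 95 % would have to be raised by crystallising 13.

The fallback sets out from 3 and comes back at 13. It exchanges the polarity of the two carbons, so the enolisable aldehyde is no longer needed. Bought tyrosol is protected with MOMCl/K2CO3 to 2-[4-(methoxymethoxy)phenyl]ethanol F1. This is carbamoylated with N,N-diisopropylcarbamoyl chloride/NaH to 2-[4-(methoxymethoxy)phenyl]ethyl N,N-diisopropylcarbamate F2. Treatment with s-BuLi/(+)-sparteine in Et2O at −78 °C removes the pro-R hydrogen and gives the configurationally stable (R)-α-lithiated carbamate F3. This adds to aldehyde 3 with retention and, after an acetic acid quench, gives the (2S)-1-aryl-1-hydroxy-3-arylpropan-2-yl carbamate F4 as a mixture of C1 epimers. LiAlH4 removes the carbamoyl group to give the (2S)-1,2-diol F5. MnO2 oxidises only the benzylic alcohol to the (S)-tris-MOM α-hydroxy ketone F6. The conditions of step 6 then convert F6 into 13.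

**Second: step 2.**
- The C3 bromide sits between two MOM ethers, so oxidative addition there is slow.
- Transfer of the bulky prenyl group may stall or leak to the reverse-prenyl isomer.

The fallback sets out from 2 and comes back at 3. The smaller allyl group is coupled first with allyltributylstannane and Pd(PPh3)4 in DMF at 90 °C, giving 3,5-diallyl-2,4-bis(methoxymethoxy)benzaldehyde F7. Both terminal alkenes are then turned into prenyl groups by cross-metathesis with excess 2-methylbut-2-ene, using second-generation Grubbs catalyst in CH2Cl2 at 40 °C. This delivers 3.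

**Third: step 3.**
- The arylacetaldehyde is fragile.
- The oxidation may give some methyl ketone, or partial loss of the acetate.

The fallback sets out from 4 and comes back at 5. Epoxidation with mCPBA in CH2Cl2 at 0 °C gives 4-(oxiran-2-yl)phenyl acetate F8. A Meinwald rearrangement with InCl3 (5 mol %) in THF at rt opens F8 at the benzylic carbon, and a hydride shift gives 5.

## Further compounds

F1 | step 5 | 2-[4-(methoxymethoxy)phenyl]ethanol | COCOc1ccc(CCO)cc1
F2 | step 5 | 2-[4-(methoxymethoxy)phenyl]ethyl N,N-diisopropylcarbamate | COCOc1ccc(CCOC(=O)N(C(C)C)C(C)C)cc1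
F3 | step 5 | (R)-α-lithiated carbamate of F2 (sparteine ligand not drawn) | [Li][C@@H](OC(=O)N(C(C)C)C(C)C)Cc1ccc(OCOC)cc1
F4 | step 5 | (2S)-1-[2,4-bis(methoxymethoxy)-3,5-diprenylphenyl]-1-hydroxy-3-[4-(methoxymethoxy)phenyl]propan-2-yl N,N-diisopropylcarbamate, C1 epimers | CC(C)=CCc1cc(C(O)[C@@H](OC(=O)N(C(C)C)C(C)C)Cc2ccc(OCOC)cc2)c(OCOC)c(CC=C(C)C)c1OCOC
F5 | step 5 | (2S)-1-[2,4-bis(methoxymethoxy)-3,5-diprenylphenyl]-3-[4-(methoxymethoxy)phenyl]propane-1,2-diol, C1 epimers | CC(C)=CCc1cc(C(O)[C@@H](O)Cc2ccc(OCOC)cc2)c(OCOC)c(CC=C(C)C)c1OCOC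
F6 | step 5 | (S)-1-[2,4-bis(methoxymethoxy)-3,5-diprenylphenyl]-2-hydroxy-3-[4-(methoxymethoxy)phenyl]propan-1-one | CC(C)=CCc1cc(C(=O)[C@@H](O)Cc2ccc(OCOC)cc2)c(OCOC)c(CC=C(C)C)c1OCOC
F7 | step 2 | 3,5-diallyl-2,4-bis(methoxymethoxy)benzaldehyde | O=Cc1cc(CC=C)c(OCOC)c(CC=C)c1OCOC
F8 | step 3 | 4-(oxiran-2-yl)phenyl acetate (racemic) | CC(=O)Oc1ccc(C2CO2)cc1
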